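**Retrosynthetic overview**

- The route rests on the vicinal pair C2 (H, methyl C1) and C16 (quaternary, methyl C17) of the cycloheptanone ring A (C2, C3, C4, C5, C7, C14, C16). Their methyls and the attached carbonyl carbon C14 are the α,β-carbons and formyl carbon of (E)-2-methylbut-2-enal.
- Late changes: butenolide ⇒ 3-furyl; C9–OH ⇒ C9 ketone (hydride delivered from C5–OH); C7 ⇒ its epimer (equilibration next to the C14 ketone).
- Ring A ⇒ C4–C5 (SmI2 Barbier) and C7–C14 (aldol) between an acyclic iodo aldehyde and (R)-3-silyloxy-2,2-dimethylcyclopentanone (ring B: C5, C7, C8, C9, C11). The C9 centre is deliberately carried in the epimeric configuration to steer C7 and C5 and is reset at the end.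
- Iodo aldehyde ⇒ ozonolysis of the enol ether C4=C19 of a temporary cyclohexene (C16, C2, C3, C4, C19, C18) ⇒ catalytic enantioselective Diels–Alder reaction of the enal with a 2-silyloxybutadiene.
- Ring order: temporary cyclohexene (made, then cleaved), ring B (from the dione), ring A (aldol, then Barbier), butenolide last.

Key step: step 2

Assumption: atoms carry the numbers of the target SMILES order (target 2R,5S,7S,9S,16R); the facial sense of the oxazaborolidinium cycloaddition and of the CBS reduction is taken from the accepted transition-state models, and the enantiomeric catalyst would be used if either ran the other way.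

**Route**

Step 1
Reactants: 1 but-3-en-2-one
Product: 2 2-(triisopropylsilyloxy)buta-1,3-diene
Conditions: i-Pr3SiOTf, Et3N, Et2O, 0 °C to rt
Reagents that add atoms: triisopropylsilyl triflate, CC(C)[Si](C(C)C)(C(C)C)OS(=O)(=O)C(F)(F)F
Why: Soft enolisation and O-silylation of the enone gives the 2-silyloxydiene; the triisopropylsilyl group is chosen over trimethylsilyl because it resists silyl transfer to a Lewis-acid-activated aldehyde and survives steps 3 and 4.

Step 2
Reactants: 2 2-(triisopropylsilyloxy)buta-1,3-diene; 3 (E)-2-methylbut-2-enal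
Product: 4 (1R,6R)-1,6-dimethyl-4-(triisopropylsilyloxy)cyclohex-3-ene-1-carbaldehyde
Conditions: (S)-1-(2-methylphenyl)-3,3-diphenyltetrahydro-1H,3H-pyrrolo[1,2-c][1,3,2]oxazaborole (20 mol%) protonated with Tf2NH, CH2Cl2, −78 to −20 °C
Reagents that add atoms: none
Why: The protonated oxazaborolidine binds the formyl oxygen of 3 with the formyl C–H held against the ring oxygen, lowers the enal LUMO and stacks the s-trans enal on a phenyl group, so the diene adds to the open face in a concerted, asynchronous [4+2] cycloaddition; the known class is the oxazaborolidinium-catalysed Diels–Alder reaction of α-substituted enals with 2-silyloxydienes. The cyclohexene (C16, C2, C3, C4, C19, C18) closes by cycloaddition, forming C2–C3 and C16–C18 in one event. The absolute configuration at C16 and C2 is set by the catalyst, which is expected to expose the face leading to (1R,6R). Their relative configuration (methyls C1 and C17 cis) follows from suprafacial addition to the E alkene. The regiochemistry (silyloxy carbon C4 para to C16) follows from bonding of the nucleophilic diene terminus next to the silyloxy carbon to the β-carbon C2. The step needs enough reactivity from a trisubstituted enal and suppression of Mukaiyama-type addition to the carbonyl, for which the electron-rich diene, the cationic Lewis acid and the bulky silyl group are chosen.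

Step 3
Reactants: 4 (1R,6R)-1,6-dimethyl-4-(triisopropylsilyloxy)cyclohex-3-ene-1-carbaldehyde
Product: 5 [(1R,6R)-1,6-dimethyl-4-(triisopropylsilyloxy)cyclohex-3-en-1-yl]methanol
Conditions: NaBH4, EtOH, 0 °C
Reagents that add atoms: none
Why: Borohydride reduction of the neopentyl aldehyde (C14) leaves the robust triisopropylsilyl enol ether untouched.

Step 4
Reactants: 5 [(1R,6R)-1,6-dimethyl-4-(triisopropylsilyloxy)cyclohex-3-en-1-yl]methanol
Product: 6 tert-butyl{[(1R,6R)-1,6-dimethyl-4-(triisopropylsilyloxy)cyclohex-3-en-1-yl]methoxy}dimethylsilane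
Conditions: t-BuMe2SiCl, imidazole, DMF, rt
Reagents that add atoms: tert-butyldimethylsilyl chloride, CC(C)(C)[Si](C)(C)Cl
Why: Standard silylation of the primary alcohol masks C14 through the cleavage and chain-building steps.

Step 5
Reactants: 6 tert-butyl{[(1R,6R)-1,6-dimethyl-4-(triisopropylsilyloxy)cyclohex-3-en-1-yl]methoxy}dimethylsilane
Product: 8 triisopropylsilyl (3R,4R)-4-[(tert-butyldimethylsilyloxy)methyl]-3,4-dimethyl-6-oxohexanoate, via α-methoxy hydroperoxide 7 (not isolated)
Conditions: O3, CH2Cl2/MeOH, −78 °C; then Me2S, −78 °C to rt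
Reagents that add atoms: ozone, [O-][O+]=O
Why: Ozonolysis of the electron-rich silyl enol ether should fragment so that the silyloxy carbon C4 leaves as the silyl ester and C19 as a carbonyl oxide, which methanol traps and Me2S reduces to the aldehyde; this opens the temporary ring into two arms at different oxidation levels.

Step 6
Reactants: 8 triisopropylsilyl (3R,4R)-4-[(tert-butyldimethylsilyloxy)methyl]-3,4-dimethyl-6-oxohexanoate; 9 3-bromofuran
Product: 11 triisopropylsilyl (3R,4R)-4-[(tert-butyldimethylsilyloxy)methyl]-6-(furan-3-yl)-6-hydroxy-3,4-dimethylhexanoate (both C19 epimers), via furan-3-yllithium 10 (not isolated)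
Conditions: 9, n-BuLi, THF, −78 °C; then 8, −78 °C; aq. NH4Cl
Reagents that add atoms: none
Why: Bromine–lithium exchange gives the 3-furyl anion, which is kept at −78 °C and should add to the aldehyde much faster than to the hindered silyl ester (organolithium 1,2-addition), forming C19–C20.

Step 7
Reactants: 11 triisopropylsilyl (3R,4R)-4-[(tert-butyldimethylsilyloxy)methyl]-6-(furan-3-yl)-6-hydroxy-3,4-dimethylhexanoate
Product: 12 triisopropylsilyl (3R,4R)-4-[(tert-butyldimethylsilyloxy)methyl]-6-(furan-3-yl)-3,4-dimethyl-6-(phenoxycarbonothioyloxy)hexanoate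
Conditions: PhOC(S)Cl, pyridine, DMAP (cat.), CH2Cl2, 0 °C to rt
Reagents that add atoms: O-phenyl chlorothionoformate, S=C(Cl)Oc1ccccc1
Why: Acylation of the secondary carbinol gives the thionocarbonate needed for radical deoxygenation under non-basic conditions that spare the silyl ester.

Step 8
Reactants: 12 triisopropylsilyl (3R,4R)-4-[(tert-butyldimethylsilyloxy)methyl]-6-(furan-3-yl)-3,4-dimethyl-6-(phenoxycarbonothioyloxy)hexanoate
Product: 13 triisopropylsilyl (3R,4R)-4-[(tert-butyldimethylsilyloxy)methyl]-6-(furan-3-yl)-3,4-dimethylhexanoate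
Conditions: Bu3SnH, AIBN (cat.), toluene, 90 °C
Reagents that add atoms: none
Why: Barton–McCombie deoxygenation through a furyl-stabilised secondary radical turns C19 into the methylene of the side chain.

Step 9
Reactants: 13 triisopropylsilyl (3R,4R)-4-[(tert-butyldimethylsilyloxy)methyl]-6-(furan-3-yl)-3,4-dimethylhexanoate
Product: 14 (3R,4R)-4-[(tert-butyldimethylsilyloxy)methyl]-6-(furan-3-yl)-3,4-dimethylhexan-1-ol
Conditions: LiAlH4, Et2O, 0 °C
Reagents that add atoms: none
Why: Hydride reduction of the silyl ester gives the primary alcohol at C4 without touching the silyl ether or the furan.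

Step 10
Reactants: 14 (3R,4R)-4-[(tert-butyldimethylsilyloxy)methyl]-6-(furan-3-yl)-3,4-dimethylhexan-1-ol
Product: 15 tert-butyl{[(2R,3R)-2-[2-(furan-3-yl)ethyl]-5-iodo-2,3-dimethylpentyl]oxy}dimethylsilane
Conditions: I2, PPh3, imidazole, CH2Cl2, 0 °C
Reagents that add atoms: iodine, II
Why: Appel iodination of the unhindered primary alcohol installs the Barbier handle at C4.

Step 11
Reactants: 15 tert-butyl{[(2R,3R)-2-[2-(furan-3-yl)ethyl]-5-iodo-2,3-dimethylpentyl]oxy}dimethylsilane
Product: 16 (2R,3R)-2-[2-(furan-3-yl)ethyl]-5-iodo-2,3-dimethylpentan-1-ol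
Conditions: HF·pyridine, pyridine/THF, 0 °C to rt
Reagents that add atoms: none
Why: Buffered fluoride cleaves the primary silyl ether without displacing the iodide or opening the furan, and without the base that would close a tetrahydropyran.

Step 12
Reactants: 16 (2R,3R)-2-[2-(furan-3-yl)ethyl]-5-iodo-2,3-dimethylpentan-1-ol
Product: 17 (2R,3R)-2-[2-(furan-3-yl)ethyl]-5-iodo-2,3-dimethylpentanal
Conditions: Dess–Martin periodinane, NaHCO3, CH2Cl2, 0 °C to rt
Reagents that add atoms: none
Why: Dess–Martin oxidation returns C14 to the aldehyde level; the aldehyde is non-enolisable because C16 is quaternary.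

Step 13
Reactants: 18 2,2-dimethylcyclopentane-1,3-dione
Product: 19 (R)-3-hydroxy-2,2-dimethylcyclopentan-1-one
Conditions: (S)-2-methyl-CBS-oxazaborolidine (20 mol%), catecholborane, toluene, −78 to −40 °C
Reagents that add atoms: none
Why: Corey–Bakshi–Shibata reduction desymmetrises the dione; with the quaternary carbon as the large group the (S)-catalyst is expected to give the (R)-carbinol, the C9 centre that serves as a temporary control element.

Step 14
Reactants: 19 (R)-3-hydroxy-2,2-dimethylcyclopentan-1-one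
Product: 20 (R)-3-(tert-butyldimethylsilyloxy)-2,2-dimethylcyclopentan-1-one
Conditions: t-BuMe2SiCl, imidazole, DMF, rt to 40 °C
Reagents that add atoms: tert-butyldimethylsilyl chloride, CC(C)(C)[Si](C)(C)Cl
Why: Silylation protects C9–OH and makes it a bulky group that shields one face of ring B.

Step 15
Reactants: 20 (R)-3-(tert-butyldimethylsilyloxy)-2,2-dimethylcyclopentan-1-one; 17 (2R,3R)-2-[2-(furan-3-yl)ethyl]-5-iodo-2,3-dimethylpentanal
Product: 22 (3R,5S)-3-(tert-butyldimethylsilyloxy)-5-[(1R,2R,3R)-2-[2-(furan-3-yl)ethyl]-1-hydroxy-5-iodo-2,3-dimethylpentyl]-2,2-dimethylcyclopentan-1-one, via lithium enolate 21 (not isolated)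
Conditions: LDA (lithium diisopropylamide), THF, −78 °C; then 17, −78 °C; aq. NH4Cl at −78 °C
Reagents that add atoms: none
Why: Lithium enolate aldol addition forms C7–C14; the E(O) enolate should react through a Zimmerman–Traxler chair on the ring face opposite the C9 silyloxy group, placing the C14 branch at C7 trans to that group, while the C14 carbinol configuration is of no consequence because it is oxidised in step 19.

Step 16
Reactants: 22 (3R,5S)-3-(tert-butyldimethylsilyloxy)-5-[(1R,2R,3R)-2-[2-(furan-3-yl)ethyl]-1-hydroxy-5-iodo-2,3-dimethylpentyl]-2,2-dimethylcyclopentan-1-one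
Product: 23 triethylsilyl ether of 22 at C14–OH
Conditions: Et3SiOTf, 2,6-lutidine, CH2Cl2, −78 °C
Reagents that add atoms: triethylsilyl triflate, CC[Si](CC)(CC)OS(=O)(=O)C(F)(F)F
Why: Silylation removes the acidic hydroxyl that would quench the organosamarium intermediate and blocks retro-aldol cleavage.

Step 17
Reactants: 23 triethylsilyl ether of 22 at C14–OH
Product: 24 cis-fused bicyclic tertiary alcohol (ring A closed; furan-3-yl in place of the butenolide; C5–OH; C14–OSiEt3; C9–OSi(t-Bu)Me2 cis to C5–OH; C7–H cis to C5–OH; C2 and C16 as in the target)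
Conditions: SmI2, HMPA, THF, −78 °C to rt
Reagents that add atoms: none
Why: SmI2 reduces the primary C–I bond to an organosamarium that adds to the C5 ketone (intramolecular Barbier reaction, known for iodoalkyl cycloalkanones including seven-membered closures); the tether on C7 should deliver C4 to its own face of the cyclopentanone, which is also the face remote from the C9 silyloxy group, so ring A closes cis-fused with the C5 configuration of the target.

Step 18
Reactants: 24 cis-fused bicyclic tertiary alcohol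
Product: 25 C5,C9,C14-triol (both silyl ethers removed; configurations as in 24)
Conditions: Bu4NF, THF, rt to 45 °C
Reagents that add atoms: none
Why: Fluoride cleaves both silyl ethers; the molecule carries no base-sensitive group at this stage.

Step 19
Reactants: 25 C5,C9,C14-triol
Product: 26 cis-fused C9,C14-diketone with free C5–OH
Conditions: Dess–Martin periodinane, NaHCO3, CH2Cl2, 0 °C to rt
Reagents that add atoms: none
Why: Dess–Martin oxidation converts both hindered secondary alcohols to ketones, spares the tertiary alcohol and the furan, and erases the temporary C9 and C14 carbinol centres.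

Step 20
Reactants: 26 cis-fused C9,C14-diketone with free C5–OH
Product: 27 cis-fused C14 ketone with C5–OH and C9–OH trans on ring B (C9 as in the target)
Conditions: Me4NBH(OAc)3, AcOH/MeCN, −30 to 0 °C
Reagents that add atoms: none
Why: Evans–Saksena reduction: the C5 hydroxyl exchanges onto boron and delivers hydride to the C9 carbonyl from its own face, giving the anti 1,3-diol (C9 S), while the C14 ketone, which in the cis-fused system lies anti to the C5 oxygen across C5–C7 and is flanked by the quaternary C16, should not be reached.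

Step 21
Reactants: 27 cis-fused C14 ketone diol
Product: 28 trans-fused C14 ketone diol (furan-3-yl analogue of the target; all five stereocentres as in the target)
Conditions: DBU, toluene, rt to 50 °C
Reagents that add atoms: none
Why: Base-mediated epimerisation through the C14 enol(ate), whose only α-hydrogen is at C7, should move the ring fusion from cis to trans, the isomer in which the C5 hydroxyl can hydrogen-bond to the C14 carbonyl and which is usually preferred for hydroazulenones with the ketone in the seven-membered ring next to the fusion.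

Step 22
Reactants: 28 trans-fused C14 ketone diol
Product: 31 target CNP0077405.3, via furan endoperoxide 29 (not isolated), via γ-hydroxybutenolide 30 (not isolated)
Conditions: O2, hν, 5,10,15,20-tetraphenylporphyrin (cat.), i-Pr2NEt, CH2Cl2, −78 °C; then NaBH4, EtOH, −20 to 0 °C; then 1 M HCl
Reagents that add atoms: oxygen, O=O
Why: Singlet oxygen adds across the furan 2,5-positions, the hindered amine removes the bridgehead proton remote from the side chain (Kornblum–DeLaMare-type opening) to place the carbonyl at C22 and the hemiacetal at C25, and borohydride reduction of the open-chain aldehyde form followed by acid lactonisation gives the 4-substituted furan-2(5H)-one, the hindered C14 ketone being expected to react far more slowly.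

**Compound list**

1 | but-3-en-2-one | C=CC(C)=O | starting material
2 | 2-(triisopropylsilyloxy)buta-1,3-diene | C=CC(=C)O[Si](C(C)C)(C(C)C)C(C)C | intermediate
3 | (E)-2-methylbut-2-enal | C/C=C(\C)C=O | starting material
4 | (1R,6R)-1,6-dimethyl-4-(triisopropylsilyloxy)cyclohex-3-ene-1-carbaldehyde | C[C@@H]1CC(O[Si](C(C)C)(C(C)C)C(C)C)=CC[C@@]1(C)C=O | intermediate
5 | [(1R,6R)-1,6-dimethyl-4-(triisopropylsilyloxy)cyclohex-3-en-1-yl]methanol | C[C@@H]1CC(O[Si](C(C)C)(C(C)C)C(C)C)=CC[C@@]1(C)CO | intermediate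
6 | tert-butyl{[(1R,6R)-1,6-dimethyl-4-(triisopropylsilyloxy)cyclohex-3-en-1-yl]methoxy}dimethylsilane | C[C@@H]1CC(O[Si](C(C)C)(C(C)C)C(C)C)=CC[C@@]1(C)CO[Si](C)(C)C(C)(C)C | intermediate
7 | triisopropylsilyl (3R,4R)-4-[(tert-butyldimethylsilyloxy)methyl]-6-hydroperoxy-6-methoxy-3,4-dimethylhexanoate (C19 epimers) | C[C@H](CC(=O)O[Si](C(C)C)(C(C)C)C(C)C)[C@@](C)(CC(OC)OO)CO[Si](C)(C)C(C)(C)C | intermediate
8 | triisopropylsilyl (3R,4R)-4-[(tert-butyldimethylsilyloxy)methyl]-3,4-dimethyl-6-oxohexanoate | C[C@H](CC(=O)O[Si](C(C)C)(C(C)C)C(C)C)[C@@](C)(CC=O)CO[Si](C)(C)C(C)(C)C | intermediate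
9 | 3-bromofuran | Brc1ccoc1 | starting material
10 | furan-3-yllithium | [Li]c1ccoc1 | intermediate
11 | triisopropylsilyl (3R,4R)-4-[(tert-butyldimethylsilyloxy)methyl]-6-(furan-3-yl)-6-hydroxy-3,4-dimethylhexanoate (C19 epimers) | C[C@H](CC(=O)O[Si](C(C)C)(C(C)C)C(C)C)[C@@](C)(CC(O)c1ccoc1)CO[Si](C)(C)C(C)(C)C | intermediate
12 | triisopropylsilyl (3R,4R)-4-[(tert-butyldimethylsilyloxy)methyl]-6-(furan-3-yl)-3,4-dimethyl-6-(phenoxycarbonothioyloxy)hexanoate (C19 epimers) | C[C@H](CC(=O)O[Si](C(C)C)(C(C)C)C(C)C)[C@@](C)(CC(OC(=S)Oc1ccccc1)c1ccoc1)CO[Si](C)(C)C(C)(C)C | intermediate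
13 | triisopropylsilyl (3R,4R)-4-[(tert-butyldimethylsilyloxy)methyl]-6-(furan-3-yl)-3,4-dimethylhexanoate | C[C@H](CC(=O)O[Si](C(C)C)(C(C)C)C(C)C)[C@@](C)(CCc1ccoc1)CO[Si](C)(C)C(C)(C)C | intermediate
14 | (3R,4R)-4-[(tert-butyldimethylsilyloxy)methyl]-6-(furan-3-yl)-3,4-dimethylhexan-1-ol | C[C@H](CCO)[C@@](C)(CCc1ccoc1)CO[Si](C)(C)C(C)(C)C | intermediate
15 | tert-butyl{[(2R,3R)-2-[2-(furan-3-yl)ethyl]-5-iodo-2,3-dimethylpentyl]oxy}dimethylsilane | C[C@H](CCI)[C@@](C)(CCc1ccoc1)CO[Si](C)(C)C(C)(C)C | intermediate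
16 | (2R,3R)-2-[2-(furan-3-yl)ethyl]-5-iodo-2,3-dimethylpentan-1-ol | C[C@H](CCI)[C@@](C)(CCc1ccoc1)CO | intermediate
17 | (2R,3R)-2-[2-(furan-3-yl)ethyl]-5-iodo-2,3-dimethylpentanal | C[C@H](CCI)[C@@](C)(CCc1ccoc1)C=O | intermediate
18 | 2,2-dimethylcyclopentane-1,3-dione | CC1(C)C(=O)CCC1=O | starting material
19 | (R)-3-hydroxy-2,2-dimethylcyclopentan-1-one | O=C1CC[C@@H](O)C1(C)C | intermediate
20 | (R)-3-(tert-butyldimethylsilyloxy)-2,2-dimethylcyclopentan-1-one | O=C1CC[C@@H](O[Si](C)(C)C(C)(C)C)C1(C)C | intermediate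
21 | lithium enolate of 20 | [Li]OC1=CC[C@@H](O[Si](C)(C)C(C)(C)C)C1(C)C | intermediate
22 | (3R,5S)-3-(tert-butyldimethylsilyloxy)-5-[(1R,2R,3R)-2-[2-(furan-3-yl)ethyl]-1-hydroxy-5-iodo-2,3-dimethylpentyl]-2,2-dimethylcyclopentan-1-one | ICC[C@@H](C)[C@@](C)(CCc1ccoc1)[C@H](O)[C@@H]1C[C@@H](O[Si](C)(C)C(C)(C)C)C(C)(C)C1=O | intermediate
23 | triethylsilyl ether of 22 at C14–OH | ICC[C@@H](C)[C@@](C)(CCc1ccoc1)[C@H](O[Si](CC)(CC)CC)[C@@H]1C[C@@H](O[Si](C)(C)C(C)(C)C)C(C)(C)C1=O | intermediate
24 | cis-fused bicyclic tertiary alcohol (C5–OH; C14–OSiEt3; C9–OSi(t-Bu)Me2 cis to C5–OH; C7–H cis to C5–OH; furan-3-yl side chain) | C[C@@H]1CC[C@]2(O)[C@@H](C[C@@H](O[Si](C)(C)C(C)(C)C)C2(C)C)[C@@H](O[Si](CC)(CC)CC)[C@]1(C)CCc1ccoc1 | intermediate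
25 | C5,C9,C14-triol (configurations as in 24) | C[C@@H]1CC[C@]2(O)[C@@H](C[C@@H](O)C2(C)C)[C@@H](O)[C@]1(C)CCc1ccoc1 | intermediate
26 | cis-fused C9,C14-diketone with C5–OH | C[C@@H]1CC[C@]2(O)[C@@H](CC(=O)C2(C)C)C(=O)[C@]1(C)CCc1ccoc1 | intermediate
27 | cis-fused C14 ketone, C5–OH and C9–OH trans (7-epimer of 28) | C[C@@H]1CC[C@]2(O)[C@@H](C[C@H](O)C2(C)C)C(=O)[C@]1(C)CCc1ccoc1 | intermediate
28 | trans-fused C14 ketone diol, furan-3-yl analogue of the target | C[C@@H]1CC[C@]2(O)[C@H](C[C@H](O)C2(C)C)C(=O)[C@]1(C)CCc1ccoc1 | intermediate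
29 | 2,5-endoperoxide of the furan of 28 (2,3,7-trioxabicyclo[2.2.1]hept-5-ene, side chain on C5; bridgehead epimers) | C[C@@H]1CC[C@]2(O)[C@H](C[C@H](O)C2(C)C)C(=O)[C@]1(C)CCC1=CC2OOC1O2 | intermediate
30 | γ-hydroxybutenolide (5-hydroxy-4-substituted furan-2(5H)-one; C25 epimers) | C[C@@H]1CC[C@]2(O)[C@H](C[C@H](O)C2(C)C)C(=O)[C@]1(C)CCC1=CC(=O)OC1O | intermediate
31 | CNP0077405.3 (2R,5S,7S,9S,16R in SMILES-order numbering) | C[C@@H]1CC[C@]2(O)[C@H](C[C@H](O)C2(C)C)C(=O)[C@]1(C)CCC1=CC(=O)OC1 | target

**Step count and risks**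

Total: 22 steps. Longest linear sequence: 20 steps (steps 1–12, then 15–22); steps 13–14 form the short branch.

Steps most likely to fail:

1. Step 17 (Barbier closure of ring A). Simple reduction of the C–I bond or of the hindered ketone may outrun seven-membered ring closure, or C4 may attack the other face of the ketone. The fallback sets out from 15 and 20 and returns at 26; it forms C4–C5 first, intermolecularly, and closes ring A at C7–C14. Ketone 20 would be dehydrogenated with 2-iodoxybenzoic acid (DMSO, 65 °C) to (R)-4-(tert-butyldimethylsilyloxy)-5,5-dimethylcyclopent-2-en-1-one F1 and iodinated (I2, pyridine, CH2Cl2) to (R)-4-(tert-butyldimethylsilyloxy)-2-iodo-5,5-dimethylcyclopent-2-en-1-one F2. Iodide 15 would be converted by iodine–lithium exchange (t-BuLi, Et2O, −78 °C) into [(3R,4R)-4-[(tert-butyldimethylsilyloxy)methyl]-6-(furan-3-yl)-3,4-dimethylhexyl]lithium F3, transmetallated with CeCl3 and added to the carbonyl of F2 anti to the silyloxy group, giving the tertiary allylic alcohol with vinyl iodide F4 (C5 as in the target). Bu4NF would give the triol F5, Dess–Martin oxidation the β-iodo enone aldehyde F6, an intramolecular Nozaki–Hiyama–Kishi reaction (CrCl2, NiCl2 cat., DMSO) the ring-A allylic alcohol F7, and a second Dess–Martin oxidation the ene-dione F8. Conjugate reduction of F8 with [(Ph3P)CuH]6 would deliver diketone 26; any C7 epimer formed converges in step 21.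

2. Step 21 (C7 equilibration). The equilibrium may not favour the trans fusion, or the basic medium may open the β-hydroxy ketone by retro-aldol cleavage (which would also scramble C5) or dehydrate it across C5–C7. The fallback sets out from 27 and returns at 28; it replaces thermodynamic by kinetic control. Compound 27 would be silylated (Me3SiOTf, 2,6-lutidine, CH2Cl2, −78 °C) to the C5,C9-bis(trimethylsilyl) ether of 27 F9 and deprotonated at C7 with KN(SiMe3)2 (THF, −78 °C) to the potassium C7=C14 enolate F10. Protonation with 2,6-di-tert-butylphenol at −78 °C, on the face of C7 opposite the bulky C5 silyloxy group, should give the trans-fused bis(trimethylsilyl) ether F11, and HF·pyridine would then release 28 without a basic step.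

3. Step 2 (key cycloaddition). The trisubstituted enal may react too slowly, the silyloxydiene may add to the carbonyl or transfer silicon, or the enantioselectivity may be insufficient. The fallback sets out from 2 and 3 and returns at 5; it keeps the same cycloaddition but takes the absolute configuration from a resolution. Me2AlCl (CH2Cl2, −78 °C) would give racemic cis-1,6-dimethyl-4-(triisopropylsilyloxy)cyclohex-3-ene-1-carbaldehyde F12, and NaBH4 the racemic alcohol F13. Esterification with (S)-2-methoxy-2-phenylacetic acid (DCC, DMAP, CH2Cl2) would give the (S)-2-methoxy-2-phenylacetate of the (1R,6R) alcohol F14 and the diastereomeric ester of the (1S,6S) alcohol F15, to be separated by chromatography or crystallisation. Cleavage of F14 with i-Bu2AlH (CH2Cl2, −78 °C) would return 5.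

**Further compounds**

F1 | step 17 | (R)-4-(tert-butyldimethylsilyloxy)-5,5-dimethylcyclopent-2-en-1-one | O=C1C=C[C@@H](O[Si](C)(C)C(C)(C)C)C1(C)C
F2 | step 17 | (R)-4-(tert-butyldimethylsilyloxy)-2-iodo-5,5-dimethylcyclopent-2-en-1-one | O=C1C(I)=C[C@@H](O[Si](C)(C)C(C)(C)C)C1(C)C
F3 | step 17 | [(3R,4R)-4-[(tert-butyldimethylsilyloxy)methyl]-6-(furan-3-yl)-3,4-dimethylhexyl]lithium | C[C@H](CC[Li])[C@@](C)(CCc1ccoc1)CO[Si](C)(C)C(C)(C)C
F4 | step 17 | tertiary allylic alcohol with vinyl iodide (C4–C5 joined; C5–OH cis to C9–OSi) | C[C@H](CC[C@]1(O)C(I)=C[C@@H](O[Si](C)(C)C(C)(C)C)C1(C)C)[C@@](C)(CCc1ccoc1)CO[Si](C)(C)C(C)(C)C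
F5 | step 17 | triol from F4 | C[C@H](CC[C@]1(O)C(I)=C[C@@H](O)C1(C)C)[C@@](C)(CCc1ccoc1)CO
F6 | step 17 | β-iodo enone aldehyde | C[C@H](CC[C@]1(O)C(I)=CC(=O)C1(C)C)[C@@](C)(CCc1ccoc1)C=O
F7 | step 17 | ring-A allylic alcohol (C14 epimers) | C[C@@H]1CC[C@]2(O)C(=CC(=O)C2(C)C)C(O)[C@]1(C)CCc1ccoc1
F8 | step 17 | C7=C8 ene-dione | C[C@@H]1CC[C@]2(O)C(=CC(=O)C2(C)C)C(=O)[C@]1(C)CCc1ccoc1
F9 | step 21 | C5,C9-bis(trimethylsilyl) ether of 27 | C[C@@H]1CC[C@]2(O[Si](C)(C)C)[C@@H](C[C@H](O[Si](C)(C)C)C2(C)C)C(=O)[C@]1(C)CCc1ccoc1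
F10 | step 21 | potassium C7=C14 enolate of F9 | C[C@@H]1CC[C@]2(O[Si](C)(C)C)C(C[C@H](O[Si](C)(C)C)C2(C)C)=C([O-])[C@]1(C)CCc1ccoc1.[K+]
F11 | step 21 | trans-fused C5,C9-bis(trimethylsilyl) ether (silyl ether of 28) | C[C@@H]1CC[C@]2(O[Si](C)(C)C)[C@H](C[C@H](O[Si](C)(C)C)C2(C)C)C(=O)[C@]1(C)CCc1ccoc1
F12 | step 2 | racemic cis-1,6-dimethyl-4-(triisopropylsilyloxy)cyclohex-3-ene-1-carbaldehyde (one enantiomer drawn) | C[C@@H]1CC(O[Si](C(C)C)(C(C)C)C(C)C)=CC[C@@]1(C)C=O
F13 | step 2 | racemic cis-[1,6-dimethyl-4-(triisopropylsilyloxy)cyclohex-3-en-1-yl]methanol (one enantiomer drawn) | C[C@@H]1CC(O[Si](C(C)C)(C(C)C)C(C)C)=CC[C@@]1(C)CO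
F14 | step 2 | [(1R,6R)-1,6-dimethyl-4-(triisopropylsilyloxy)cyclohex-3-en-1-yl]methyl (S)-2-methoxy-2-phenylacetate | C[C@@H]1CC(O[Si](C(C)C)(C(C)C)C(C)C)=CC[C@@]1(C)COC(=O)[C@@H](OC)c1ccccc1
F15 | step 2 | [(1S,6S)-1,6-dimethyl-4-(triisopropylsilyloxy)cyclohex-3-en-1-yl]methyl (S)-2-methoxy-2-phenylacetate | C[C@H]1CC(O[Si](C(C)C)(C(C)C)C(C)C)=CC[C@]1(C)COC(=O)[C@@H](OC)c1ccccc1
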